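**Strategy**

The plan cuts the two bonds that flank the C1–C2 unit of the tridecane chain: the bond from the benzene ring to benzylic C1 and the C2–C3 bond to the undecyl group. C1 and the oxygen-bearing C2 form an ethylene unit held between the arene and the alkyl chain, so a vinyl group on boron can supply both carbons. A palladium-catalysed conjunctive coupling of a lithium undecyl(vinyl)borate with an aryl triflate makes both bonds and sets C2 as a C–B stereocentre in one operation; oxidation then turns C–B into C–O with retention. The precursors are vinylboronic acid pinacol ester, halide-free undecyllithium and 3-(benzyloxy)-5-methoxyphenyl triflate.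

Key step: step 4

Remark (assumption): the absolute sense of induction of the ligand is not derived here; the (Rp,Rp) enantiomer of MandyPhos is written, the configuration of 9 is to be checked on the first run (Mosher esters), and the equally available (Sp,Sp) ligand is used instead if the sense proves opposite.

Remark (design): undecyllithium is made from the chloride and lithium metal in hexane, not by halogen–lithium exchange. Exchange would leave soluble lithium halide, which binds the cationic arylpalladium and blocks alkene coordination; LiCl is insoluble in hexane and is filtered off.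

**Route**

Step 1
Reactants: 1 5-methoxyresorcinol (2 equiv)
Product: 2 3-(benzyloxy)-5-methoxyphenol
Conditions: BnBr (1.0 equiv), K2CO3 (1.1 equiv), acetone, reflux
Reagents that add atoms: benzyl bromide, BrCc1ccccc1
Why: Williamson ether synthesis: the phenoxide displaces bromide from benzyl bromide, and keeping the diol in twofold excess should hold bis-benzylation down, the neutral bis-ether and the water-soluble diol being removed by extraction and chromatography.

Step 2
Reactants: 2 3-(benzyloxy)-5-methoxyphenol
Product: 3 3-(benzyloxy)-5-methoxyphenyl trifluoromethanesulfonate
Conditions: Tf2O (1.2 equiv), pyridine (2 equiv), CH2Cl2, 0 °C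
Reagents that add atoms: trifluoromethanesulfonic anhydride, O=S(=O)(OS(=O)(=O)C(F)(F)F)C(F)(F)F
Why: O-Sulfonylation of a phenol with triflic anhydride and pyridine is fast at 0 °C and leaves the benzyl and methyl aryl ethers untouched.

Step 3
Reactants: 4 1-chloroundecane
Product: 5 undecyllithium (titrated hexane solution)
Conditions: Li dispersion (about 1% Na, 2.5 equiv), hexane, 50 °C; filtration from LiCl under argon; titration
Reagents that add atoms: lithium metal, [Li]
Why: Direct reductive lithiation of a primary alkyl chloride by lithium metal in a hydrocarbon gives the alkyllithium in solution while LiCl, which is insoluble in hexane, is filtered off, so that the reagent carries almost no halide into step 4.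

Step 4
Reactants: 6 vinylboronic acid pinacol ester (1.2 equiv); 5 undecyllithium (1.2 equiv); 3 3-(benzyloxy)-5-methoxyphenyl trifluoromethanesulfonate (1.0 equiv)
Product: 8 2-[(2R)-1-(3-benzyloxy-5-methoxyphenyl)tridecan-2-yl]-4,4,5,5-tetramethyl-1,3,2-dioxaborolane, via lithium pinacolato(undecyl)(vinyl)borate 7 (not isolated)
Conditions: 6, 5, Et2O, 0 °C to rt, then solvent removed; 3, Pd(OAc)2 (2 mol%), (Rp,Rp)-MandyPhos [1,1'-bis(diphenylphosphino)-2,2'-bis((S)-α-(dimethylamino)benzyl)ferrocene] (2.4 mol%), THF, 60 °C, 14 h
Reagents that add atoms: none
Why: Pd(OAc)2 is reduced in the flask to zerovalent palladium, which adds oxidatively to the C–O bond of triflate 3 to give a cationic divalent arylpalladium complex that binds the vinyl group of borate 7; this π-activation induces a 1,2-metallate shift in which undecyl moves from boron to the α-carbon (C2–C3 bond) anti to palladium while the Pd–C1 bond forms, and reductive elimination then makes the aryl–C1 bond and returns zerovalent palladium. The closest known reaction type is the palladium-catalysed enantioselective conjunctive cross-coupling of vinylboron ate complexes with aryl triflates, for which primary alkyl migrating groups and alkoxy-substituted aryl triflates are established. No ring is closed. The C2 stereocentre is set by the chiral ferrocenyl bisphosphine, which dictates the face of the bound alkene that the arylpalladium occupies, the anti migration then translating that facial choice into the (R) C–B centre. The step needs the metallate shift to outrun direct vinyl transmetalation (Suzuki–Miyaura product) and β-hydride elimination, which the wide-bite-angle ligand, the weakly coordinating triflate counter-ion and the halide-lean borate should secure. Undecyl migrates rather than a pinacol oxygen because the alkoxy ligands are tied into the five-membered dioxaborolane and are poor migrating groups.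

Step 5
Reactants: 8 2-[(2R)-1-(3-benzyloxy-5-methoxyphenyl)tridecan-2-yl]-4,4,5,5-tetramethyl-1,3,2-dioxaborolane
Product: 9 (2R)-1-(3-benzyloxy-5-methoxyphenyl)tridecan-2-ol
Conditions: H2O2 (30% aq), NaOH (3 M aq), THF, 0 °C to rt
Reagents that add atoms: hydrogen peroxide, OO
Why: Alkaline hydrogen peroxide oxidation of the boronic ester: hydroperoxide adds to boron and C2 migrates from boron to oxygen with retention, so the (R) C–B centre becomes the (R) carbinol (the descriptor is unchanged), while the aryl ethers are inert.

Step 6
Reactants: 9 (2R)-1-(3-benzyloxy-5-methoxyphenyl)tridecan-2-ol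
Product: 10 (2R)-1-(3-benzyloxy-5-methoxyphenyl)tridecan-2-yl acetate
Conditions: Ac2O (1.5 equiv), pyridine (3 equiv), DMAP (5 mol%), CH2Cl2, rt
Reagents that add atoms: acetic anhydride, CC(=O)OC(C)=O
Why: DMAP-catalysed acylation (nucleophilic catalysis) of the only free hydroxyl group; the phenol is still masked as its benzyl ether, so no aryl acetate can form and the stereocentre is not touched.

Step 7
Reactants: 10 (2R)-1-(3-benzyloxy-5-methoxyphenyl)tridecan-2-yl acetate
Product: 11 (2R)-1-(3-hydroxy-5-methoxyphenyl)tridecan-2-yl acetate (target)
Conditions: H2 (1 atm), Pd/C (10 wt% Pd on carbon), EtOAc, rt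
Reagents that add atoms: none
Why: Catalytic hydrogenolysis cleaves the benzylic C–O bond of the aryl benzyl ether to give the phenol and toluene, while the acetate sits on a homobenzylic carbon, is not a benzylic C–O bond and should survive neutral conditions in ethyl acetate.

**Compound list**

1 | 5-methoxyresorcinol (5-methoxybenzene-1,3-diol) | COc1cc(O)cc(O)c1 | starting material
2 | 3-(benzyloxy)-5-methoxyphenol | COc1cc(O)cc(OCc2ccccc2)c1 | intermediate
3 | 3-(benzyloxy)-5-methoxyphenyl trifluoromethanesulfonate | COc1cc(OCc2ccccc2)cc(OS(=O)(=O)C(F)(F)F)c1 | intermediate
4 | 1-chloroundecane | CCCCCCCCCCCCl | starting material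
5 | undecyllithium | [Li]CCCCCCCCCCC | intermediate
6 | vinylboronic acid pinacol ester (4,4,5,5-tetramethyl-2-vinyl-1,3,2-dioxaborolane) | C=CB1OC(C)(C)C(C)(C)O1 | starting material
7 | lithium pinacolato(undecyl)(vinyl)borate (four-coordinate boron ate complex) | [Li+].C=C[B-]1(CCCCCCCCCCC)OC(C)(C)C(C)(C)O1 | intermediate
8 | 2-[(2R)-1-(3-benzyloxy-5-methoxyphenyl)tridecan-2-yl]-4,4,5,5-tetramethyl-1,3,2-dioxaborolane | CCCCCCCCCCC[C@H](Cc1cc(OCc2ccccc2)cc(OC)c1)B1OC(C)(C)C(C)(C)O1 | intermediate
9 | (2R)-1-(3-benzyloxy-5-methoxyphenyl)tridecan-2-ol | CCCCCCCCCCC[C@H](Cc1cc(OCc2ccccc2)cc(OC)c1)O | intermediate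
10 | (2R)-1-(3-benzyloxy-5-methoxyphenyl)tridecan-2-yl acetate | CCCCCCCCCCC[C@H](Cc1cc(OCc2ccccc2)cc(OC)c1)OC(C)=O | intermediate
11 | (2R)-1-(3-hydroxy-5-methoxyphenyl)tridecan-2-yl acetate | CCCCCCCCCCC[C@H](Cc1cc(O)cc(OC)c1)OC(C)=O | target

**Step count and risk**

Total step count: 7. Longest linear sequence: 6 steps (steps 1, 2, 4, 5, 6, 7 from compound 1); step 3 is a one-step side branch from compound 4.

Steps most likely to fail:

1. Step 4. The arylpalladium may bind the vinyl borate with poor facial discrimination, or transfer of the vinyl group to palladium may compete with the metallate shift, so that the coupling may proceed with low enantioselectivity or low conversion. The fallback sets out from 3 and comes back at 9. Triflate 3 would be coupled with allyltributylstannane (Stille coupling; Pd(PPh3)4, LiCl, DMF, 80 °C) to give 1-allyl-3-(benzyloxy)-5-methoxybenzene F1. Epoxidation with mCPBA (CH2Cl2, NaHCO3, 0 °C to rt) would give racemic 2-[(3-benzyloxy-5-methoxyphenyl)methyl]oxirane F2. Hydrolytic kinetic resolution with water (0.55 equiv) and the chiral (salen)Co(OAc) catalyst (the acetate of trivalent cobalt with N,N'-bis(3,5-di-tert-butylsalicylidene)cyclohexane-1,2-diamine; the enantiomer that consumes the (R)-epoxide, expected to be the (S,S) complex) would leave (2S)-2-[(3-benzyloxy-5-methoxyphenyl)methyl]oxirane F3. Copper-catalysed opening at the terminal carbon with decylmagnesium bromide (CuI 10 mol%, THF, −30 °C) would then give 9, which continues with step 6. The stereocentre then comes from a resolution that does not depend on the size of the groups flanking C2, at the price of half of the epoxide.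

2. Step 3. Wurtz-type coupling and incomplete insertion at the lithium surface may give a weak solution whose titre and residual chloride make the borate stoichiometry unreliable. The fallback sets out from 4 and comes back at 7, with the roles of the two boron substituents exchanged. Chloride 4 would be converted with Mg turnings in THF into undecylmagnesium chloride F4, which is quenched with 2-isopropoxy-4,4,5,5-tetramethyl-1,3,2-dioxaborolane to give 2-undecyl-4,4,5,5-tetramethyl-1,3,2-dioxaborolane F5, a stable boronic ester that can be purified free of halide. Addition of vinyllithium F6 (prepared halide-free from tetravinylstannane and n-BuLi in pentane) to F5 in Et2O at 0 °C would give the same borate 7, which enters the palladium-catalysed stage of step 4 unchanged.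

3. Step 1. The second phenol is alkylated at a rate similar to the first, so over-benzylation may erode the amount of mono-ether and complicate its separation. The fallback sets out from 1 and comes back at 2. Exhaustive benzylation (BnBr 2.5 equiv, K2CO3, DMF, 60 °C) would give 1,3-bis(benzyloxy)-5-methoxybenzene F7. NaSEt (1.5 equiv, DMF, 100 °C) would then remove one benzyl group by SN2 attack at the benzylic carbon; the phenoxide that results slows a second dealkylation, which is the known basis of thiolate mono-dealkylation of resorcinol diethers. Acidic work-up would return 2; some competing O-demethylation is to be expected and would be removed by chromatography.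

**Further compounds**

F1 | step 4 | 1-allyl-3-(benzyloxy)-5-methoxybenzene | C=CCc1cc(OCc2ccccc2)cc(OC)c1
F2 | step 4 | racemic 2-[(3-benzyloxy-5-methoxyphenyl)methyl]oxirane | COc1cc(CC2CO2)cc(OCc3ccccc3)c1
F3 | step 4 | (2S)-2-[(3-benzyloxy-5-methoxyphenyl)methyl]oxirane | COc1cc(C[C@H]2CO2)cc(OCc3ccccc3)c1
F4 | step 3 | undecylmagnesium chloride | CCCCCCCCCCC[Mg]Cl
F5 | step 3 | 2-undecyl-4,4,5,5-tetramethyl-1,3,2-dioxaborolane | CCCCCCCCCCCB1OC(C)(C)C(C)(C)O1
F6 | step 3 | vinyllithium | [Li]C=C
F7 | step 1 | 1,3-bis(benzyloxy)-5-methoxybenzene | COc1cc(OCc2ccccc2)cc(OCc2ccccc2)c1
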